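**Plan**

- Numbering used throughout: cyclohexene C1 (quaternary; carries CH3 and the styryl carbon Ca, then Cb, then coumarin A), C2, C3, C4 (alkene carbon with CH3), C5 (alkene CH), C6 (CH carrying coumarin B at its C8).
- Retrosynthetic cuts, in order: Cb–C8 of coumarin A (Heck), Ca=Cb (Wittig, back to an ester on C1), then C6–aryl and C1–CH3 together in one operation.
- Enabling feature: C6 and C1 are the β- and α-carbons of a cyclohexa-1,3-diene-1-carboxylate whose ester carbon is Ca and whose second alkene is already the C4=C5 alkene with its methyl group.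
- Forward: the only carbocycle comes from a Diels–Alder reaction of isoprene with methyl propiolate and is isomerised into conjugation; 5,7-dimethoxycoumarin is iodinated at C8 and borylated; dienoate, boronate and iodomethane are joined; the ester is taken to the aldehyde, methylenated, and the vinyl group is arylated with the same 8-iodocoumarin.
- Stereochemistry: C6 from the chiral diene ligand on rhodium; C1 from methylation of the enolate anti to the C6 aryl group; the E alkene from the Heck β-hydride elimination.

Key step: step 5

Assumption: one enantiomer of the diene ligand is taken to deliver the aryl group to the Re face of C6 of dienoate 4; a calibration run settles which.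

**Route**

Step 1
Reactants: 1 isoprene; 2 methyl propiolate
Product: 3 methyl 4-methylcyclohexa-1,4-diene-1-carboxylate
Conditions: AlCl3 (20 mol %), CH2Cl2, 0 °C to rt, isoprene in excess; any regioisomeric adduct removed by chromatography
Reagents that add atoms: none
Why: Lewis-acid-promoted Diels–Alder reaction of a 2-substituted diene with an alkynoate, in which the unsubstituted terminus next to the methyl-bearing carbon of isoprene bonds to the β-carbon of the propiolate and should favour the 1,4-disposed adduct; no stereocentre is formed.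

Step 2
Reactants: 3 methyl 4-methylcyclohexa-1,4-diene-1-carboxylate
Product: 4 methyl 4-methylcyclohexa-1,3-diene-1-carboxylate
Conditions: DBU (20 mol %), THF, 60 °C, argon
Reagents that add atoms: none
Why: base-mediated prototropic isomerisation, in which the doubly allylic γ-hydrogen is removed and the pentadienyl anion is reprotonated at its far end, should settle under equilibrating conditions on the linearly conjugated dienoate, with air excluded to prevent aromatisation.

Step 3
Reactants: 5 5,7-dimethoxycoumarin
Product: 6 8-iodo-5,7-dimethoxycoumarin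
Conditions: N-iodosuccinimide (1.05 equiv), CF3CO2H (10 mol %), MeCN, rt, dark
Reagents that add atoms: N-iodosuccinimide, O=C1CCC(=O)N1I
Why: electrophilic aromatic iodination should go to C8, which is activated by the 7-methoxy group (ortho), the 5-methoxy group (para) and the ring oxygen (ortho) and is less crowded than C6 between two methoxy groups, while the pyranone C3 stays untouched under ionic, acid-catalysed conditions.

Step 4
Reactants: 6 8-iodo-5,7-dimethoxycoumarin
Product: 7 5,7-dimethoxy-8-(4,4,5,5-tetramethyl-1,3,2-dioxaborolan-2-yl)-2H-chromen-2-one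
Conditions: bis(pinacolato)diboron (1.2 equiv), PdCl2(dppf) (5 mol %), KOAc (3 equiv), 1,4-dioxane, 90 °C
Reagents that add atoms: bis(pinacolato)diboron, CC1(C)OB(OC1(C)C)B1OC(C)(C)C(C)(C)O1
Why: Miyaura borylation, in which zerovalent palladium inserts into the C–I bond, acetate assists transmetalation with the diboron and reductive elimination gives the aryl boronate, with the weak base sparing the lactone and suppressing biaryl coupling.

Step 5
Reactants: 4 methyl 4-methylcyclohexa-1,3-diene-1-carboxylate; 7 5,7-dimethoxy-8-(4,4,5,5-tetramethyl-1,3,2-dioxaborolan-2-yl)-2H-chromen-2-one; 8 iodomethane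
Product: 11 methyl (1S,2S)-2-(5,7-dimethoxy-2-oxo-2H-chromen-8-yl)-1,4-dimethylcyclohex-3-ene-1-carboxylate, via pinacolboron ketene acetal 9 (not isolated), via potassium ester enolate 10 (not isolated)
Conditions: [RhCl(C2H4)2]2 (2.5 mol %), chiral 2,5-diphenylbicyclo[2.2.2]octa-2,5-diene (5.5 mol %) of the sense that gives (1S,2S)-11, KOtBu (10 mol %), 7 (1.5 equiv), toluene, 60 °C, anhydrous; then KOtBu (1 equiv per boron), THF, −78 °C; then MeI (3 equiv), −78 to 0 °C
Reagents that add atoms: potassium tert-butoxide, CC(C)(C)[O-].[K+] (supplies the potassium of intermediate 10; no atom of it remains in 11)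
Why: Proposed new method: an aryl–rhodium species, formed from 7 and a monovalent rhodium tert-butoxide, carbometalates the C1=C6 bond of 4 with the aryl group going to C6, and the resulting oxa-π-allyl rhodium hands its enolate to the boron of a second molecule of 7 to give 9 and fresh aryl–rhodium, after which tert-butoxide takes the boron off 9 and the potassium enolate 10 is C-methylated by 8. The closest known reaction type is the rhodium-catalysed asymmetric 1,4-addition of 9-aryl-9-borabicyclo[3.3.1]nonanes or aryltitanium reagents to enones under aprotic conditions followed by alkylation of the boron or titanium enolate, carried over here to an α-substituted dienoate, a pinacol boronate and a di-ortho-substituted aryl group. No ring is formed, so no mode of closure applies. The C6 stereocentre is set by the chiral diene on rhodium, which exposes the Re face of C6 to the migrating aryl group. The C1 stereocentre is set by the substrate, because allylic 1,3-strain in the exocyclic enolate pushes the C6 aryl group pseudoaxial and iodomethane enters from the opposite face, leaving methyl trans and the ester cis to the aryl group. The step needs 1,4- over 1,6-addition, which the fully substituted C4 terminus secures, attack on the dienoate over the coumarin C3=C4 bond, which the 5- and 7-methoxy donors deactivate and the peri 5-methoxy group shields, and C- over O-methylation, which the soft electrophile favours.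

Step 6
Reactants: 11 methyl (1S,2S)-2-(5,7-dimethoxy-2-oxo-2H-chromen-8-yl)-1,4-dimethylcyclohex-3-ene-1-carboxylate
Product: 12 (1S,2S)-2-(5,7-dimethoxy-2-oxo-2H-chromen-8-yl)-1,4-dimethylcyclohex-3-ene-1-carboxylic acid
Conditions: LiI (5 equiv), pyridine, reflux; then 1 M HCl
Reagents that add atoms: none
Why: SN2 dealkylation by iodide at the unhindered ester methyl carbon is insensitive to the crowding at the quaternary acyl carbon and should leave the lactone, the aryl methyl ethers (which need much higher temperatures) and both stereocentres untouched.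

Step 7
Reactants: 12 (1S,2S)-2-(5,7-dimethoxy-2-oxo-2H-chromen-8-yl)-1,4-dimethylcyclohex-3-ene-1-carboxylic acid
Product: 14 (1S,2S)-2-(5,7-dimethoxy-2-oxo-2H-chromen-8-yl)-1,4-dimethylcyclohex-3-ene-1-carbaldehyde, via acyl chloride 13 (not isolated)
Conditions: (COCl)2 (1.5 equiv), DMF (5 mol %), CH2Cl2, 0 °C to rt; evaporate; LiAlH(OtBu)3 (1.05 equiv), THF, −78 °C
Reagents that add atoms: oxalyl chloride, O=C(Cl)C(Cl)=O (supplies the chlorine of intermediate 13; no non-hydrogen atom of it remains in 14)
Why: acyl chloride formation followed by partial reduction with the bulky, mild hydride LiAlH(OtBu)3 is a classical acid-to-aldehyde sequence in which the acyl chloride should outpace the conjugated lactone at −78 °C and the hindered, non-enolisable aldehyde should resist further reduction.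

Step 8
Reactants: 14 (1S,2S)-2-(5,7-dimethoxy-2-oxo-2H-chromen-8-yl)-1,4-dimethylcyclohex-3-ene-1-carbaldehyde
Product: 15 8-[(1R,6R)-6-ethenyl-3,6-dimethylcyclohex-2-en-1-yl]-5,7-dimethoxy-2H-chromen-2-one
Conditions: Ph3PCH3Br (1.3 equiv), KN(SiMe3)2 (1.2 equiv), THF, 0 °C; then 14, −78 °C to rt
Reagents that add atoms: methyltriphenylphosphonium bromide, C[P+](c1ccccc1)(c1ccccc1)c1ccccc1.[Br-]
Why: Wittig methylenation with the preformed ylide should take the aldehyde, which is far more electrophilic than the lactone and has no α-hydrogen to epimerise, to the vinyl group without creating or disturbing a stereocentre.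

Step 9
Reactants: 15 8-[(1R,6R)-6-ethenyl-3,6-dimethylcyclohex-2-en-1-yl]-5,7-dimethoxy-2H-chromen-2-one; 6 8-iodo-5,7-dimethoxycoumarin
Product: 16 8-[(1R,6R)-6-[(E)-2-(5,7-dimethoxy-2-oxo-2H-chromen-8-yl)ethenyl]-3,6-dimethylcyclohex-2-en-1-yl]-5,7-dimethoxy-2H-chromen-2-one
Conditions: Pd(OAc)2 (10 mol %), Bu4NCl (1 equiv), NaHCO3 (2.5 equiv), DMF, 85 °C, argon
Reagents that add atoms: none
Why: Mizoroki–Heck arylation of a vinyl group on a quaternary carbon, well matched by couplings of iodocoumarins with 2-methylbut-3-en-2-ol, should place the aryl group on the terminal carbon and, with only benzylic hydrogens available for syn β-hydride elimination, give the E alkene without double-bond migration.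

**Compound list**

1 | isoprene (2-methylbuta-1,3-diene) | C=CC(C)=C | starting material
2 | methyl propiolate | C#CC(=O)OC | starting material
3 | methyl 4-methylcyclohexa-1,4-diene-1-carboxylate | COC(=O)C1=CCC(C)=CC1 | intermediate
4 | methyl 4-methylcyclohexa-1,3-diene-1-carboxylate | COC(=O)C1=CC=C(C)CC1 | intermediate
5 | 5,7-dimethoxycoumarin (5,7-dimethoxy-2H-chromen-2-one) | COc1cc(OC)c2ccc(=O)oc2c1 | starting material
6 | 8-iodo-5,7-dimethoxycoumarin (8-iodo-5,7-dimethoxy-2H-chromen-2-one) | COc1cc(OC)c2ccc(=O)oc2c1I | intermediate
7 | 5,7-dimethoxy-8-(4,4,5,5-tetramethyl-1,3,2-dioxaborolan-2-yl)-2H-chromen-2-one | CC1(C)OB(OC1(C)C)c1c(OC)cc(OC)c2ccc(=O)oc12 | intermediate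
8 | iodomethane | CI | starting material
9 | 2-{[(2S)-2-(5,7-dimethoxy-2-oxo-2H-chromen-8-yl)-4-methylcyclohex-3-en-1-ylidene](methoxy)methoxy}-4,4,5,5-tetramethyl-1,3,2-dioxaborolane (pinacolboron ketene acetal, enolate geometry undefined) | COC(OB1OC(C)(C)C(C)(C)O1)=C1CCC(C)=C[C@H]1c1c(OC)cc(OC)c2ccc(=O)oc12 | intermediate (not isolated)
10 | potassium [(2S)-2-(5,7-dimethoxy-2-oxo-2H-chromen-8-yl)-4-methylcyclohex-3-en-1-ylidene](methoxy)methanolate (potassium ester enolate) | COC([O-])=C1CCC(C)=C[C@H]1c1c(OC)cc(OC)c2ccc(=O)oc12.[K+] | intermediate (not isolated)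
11 | methyl (1S,2S)-2-(5,7-dimethoxy-2-oxo-2H-chromen-8-yl)-1,4-dimethylcyclohex-3-ene-1-carboxylate (ester cis to aryl, methyl trans) | COC(=O)[C@@]1(C)CCC(C)=C[C@H]1c1c(OC)cc(OC)c2ccc(=O)oc12 | intermediate
12 | (1S,2S)-2-(5,7-dimethoxy-2-oxo-2H-chromen-8-yl)-1,4-dimethylcyclohex-3-ene-1-carboxylic acid | OC(=O)[C@@]1(C)CCC(C)=C[C@H]1c1c(OC)cc(OC)c2ccc(=O)oc12 | intermediate
13 | (1S,2S)-2-(5,7-dimethoxy-2-oxo-2H-chromen-8-yl)-1,4-dimethylcyclohex-3-ene-1-carbonyl chloride | ClC(=O)[C@@]1(C)CCC(C)=C[C@H]1c1c(OC)cc(OC)c2ccc(=O)oc12 | intermediate (not isolated)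
14 | (1S,2S)-2-(5,7-dimethoxy-2-oxo-2H-chromen-8-yl)-1,4-dimethylcyclohex-3-ene-1-carbaldehyde | O=C[C@@]1(C)CCC(C)=C[C@H]1c1c(OC)cc(OC)c2ccc(=O)oc12 | intermediate
15 | 8-[(1R,6R)-6-ethenyl-3,6-dimethylcyclohex-2-en-1-yl]-5,7-dimethoxy-2H-chromen-2-one | C=C[C@@]1(C)CCC(C)=C[C@H]1c1c(OC)cc(OC)c2ccc(=O)oc12 | intermediate
16 | 8-[(1R,6R)-6-[(E)-2-(5,7-dimethoxy-2-oxo-2H-chromen-8-yl)ethenyl]-3,6-dimethylcyclohex-2-en-1-yl]-5,7-dimethoxy-2H-chromen-2-one (CNP0164660.2) | COc1cc(OC)c2ccc(=O)oc2c1/C=C/[C@@]1(C)CCC(C)=C[C@H]1c1c(OC)cc(OC)c2ccc(=O)oc12 | target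

**Summary**

Total step count: 9.
Longest linear sequence: 7 steps (steps 1, 2, 5, 6, 7, 8, 9; the coumarin branch through steps 3, 4, 5–9 is equally long).

**Steps most likely to fail**

Step 5. The rhodium enolate may fail to pass to the pinacol boronate under anhydrous conditions, protodeboronation of the hindered boronate may outrun carbometalation, or tert-butoxide may open the lactone before the enolate is methylated. The fallback sets out from 4 and 7 and separates the two bond formations into known operations. Rhodium-catalysed asymmetric 1,4-addition under protic conditions ([RhCl(C2H4)2]2, the same chiral diene, aqueous K3PO4, 1,4-dioxane, 50 °C), in which water hydrolyses the rhodium enolate and turns the catalyst over, should give methyl (2R)-2-(5,7-dimethoxy-2-oxo-2H-chromen-8-yl)-4-methylcyclohex-3-ene-1-carboxylate F1 as a mixture of C1 epimers. Deprotonation of this ester with KN(SiMe3)2 in THF at −78 °C and alkylation of the enolate with iodomethane 8, again anti to the aryl group, should return the route at 11.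

Step 7. The hydride may over-reduce the aldehyde, attack the lactone, or react too slowly with the hindered acyl chloride. The fallback sets out from acyl chloride 13, made from 12 as in step 7, and avoids nucleophilic hydride altogether. Ethanethiol and Et3N in CH2Cl2 at 0 °C should give S-ethyl (1S,2S)-2-(5,7-dimethoxy-2-oxo-2H-chromen-8-yl)-1,4-dimethylcyclohex-3-ene-1-carbothioate F2. Fukuyama reduction of this thioester (Et3SiH, palladium on carbon, acetone, rt) should return the route at aldehyde 14.

Step 9. Insertion of the hindered vinyl group into the crowded, electron-rich aryl–palladium species may be slow, allowing dehalogenation of 6 or arylation at a coumarin C3=C4 bond to compete. The fallback sets out from aldehyde 14 and reverses the polarity of the coupling. Takai iodo-olefination (CrCl2, CHI3, THF, 0 °C to rt) should give 8-[(1R,6S)-6-[(E)-2-iodoethenyl]-3,6-dimethylcyclohex-2-en-1-yl]-5,7-dimethoxy-2H-chromen-2-one F3. Suzuki–Miyaura coupling of this vinyl iodide with boronate 7 (Pd(PPh3)4, aqueous K3PO4, 1,4-dioxane, 80 °C), with retention of the E geometry, should return the route at target 16.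

**Further compounds**

F1 | step 5 | methyl (2R)-2-(5,7-dimethoxy-2-oxo-2H-chromen-8-yl)-4-methylcyclohex-3-ene-1-carboxylate (C1 epimers) | COC(=O)C1CCC(C)=C[C@H]1c1c(OC)cc(OC)c2ccc(=O)oc12
F2 | step 7 | S-ethyl (1S,2S)-2-(5,7-dimethoxy-2-oxo-2H-chromen-8-yl)-1,4-dimethylcyclohex-3-ene-1-carbothioate | CCSC(=O)[C@@]1(C)CCC(C)=C[C@H]1c1c(OC)cc(OC)c2ccc(=O)oc12
F3 | step 9 | 8-[(1R,6S)-6-[(E)-2-iodoethenyl]-3,6-dimethylcyclohex-2-en-1-yl]-5,7-dimethoxy-2H-chromen-2-one | I/C=C/[C@@]1(C)CCC(C)=C[C@H]1c1c(OC)cc(OC)c2ccc(=O)oc12
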